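The bridgehead C5 of the 6-oxabicyclo[3.2.1]octane core has two roles. It is the carbinol carbon of an aldol between C8 and a methyl ketone, and it is the oxygen-bearing end of the bridge O6–C7 that leads to the other bridgehead C1. One open chain can therefore close both the carbocycle C1–C2–C3–C4–C5–C8 and the five-membered ring C1–C7–O6–C5–C8.
Late disconnections: the aryl ether (Mitsunobu reaction with umbelliferone), the E-trisubstituted alkene (B-alkyl Suzuki coupling of a C8 vinyl group with the E-enol triflate of ethyl acetoacetate), and the C7 methylene (lactone, then lactol, then ether).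
Key disconnection: C8–C5 by enamine aldol (carbocycle first), then O6–C7 by lactonization (bridge second), in one flask from an acyclic keto aldehyde ester. This fixes C5 and C8.
The acyclic precursor carries only C2 and C1. C2 comes from Noyori hydrogenation of a β-keto ester, and C1 from two Fráter–Seebach alkylations, allyl first and methyl second, which is the order that gives the required C1/C2 relation. A double ozonolysis then unmasks both carbonyl groups.

Key step: step 7

Remark: the locants C1–C8 and O6 of the bicyclic core are used for the same atoms in all open-chain precursors.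

Step 1
Reactants: 1 methyl acetoacetate; 2 methallyl chloride
Product: 4 methyl 6-methyl-3-oxohept-6-enoate, via acetoacetate dianion 3 (not isolated)
Conditions: NaH, THF, 0 °C; n-BuLi, 0 °C; 2, 0 °C to rt; 1 M HCl
Reagents that add atoms: none
Why: Acetoacetate dianion alkylation: the second deprotonation creates the more reactive terminal carbanion, which alone is alkylated by the allylic chloride (SN2), and no stereocentre is formed.

Step 2
Reactants: 4 methyl 6-methyl-3-oxohept-6-enoate
Product: 5 methyl (3R)-3-hydroxy-6-methylhept-6-enoate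
Conditions: RuCl2[(R)-BINAP] (0.2 mol %), H2 (10 atm), MeOH, 50 °C
Reagents that add atoms: none
Why: Noyori asymmetric hydrogenation: the β-keto ester chelates ruthenium and (R)-BINAP directs hydride to the face that gives the (R)-carbinol (the sense known for methyl acetoacetate), which sets C2 of the core, while the remote, non-chelating 1,1-disubstituted alkene should be left alone by the halide-containing catalyst.

Step 3
Reactants: 5 methyl (3R)-3-hydroxy-6-methylhept-6-enoate; 6 allyl bromide
Product: 8 methyl (2R,3R)-3-hydroxy-6-methyl-2-(prop-2-en-1-yl)hept-6-enoate, via dilithium alkoxide enolate 7 (not isolated)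
Conditions: LiN(i-Pr)2 (2.2 equiv), THF, −78 to −20 °C; 6, DMPU, −78 to −10 °C; 1 M HCl
Reagents that add atoms: none
Why: Fráter–Seebach alkylation: the lithium-chelated alkoxide enolate is allylated anti to the C3 side chain, and although the anti (2R,3R) isomer is expected, this α-centre is planarized again in step 4, so its purity does not matter.

Step 4
Reactants: 8 methyl (2R,3R)-3-hydroxy-6-methyl-2-(prop-2-en-1-yl)hept-6-enoate
Product: 10 methyl (2S,3R)-3-hydroxy-2,6-dimethyl-2-(prop-2-en-1-yl)hept-6-enoate, via dilithium alkoxide enolate 9 (not isolated)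
Conditions: LiN(i-Pr)2 (2.5 equiv), THF, −78 to 0 °C; MeI, DMPU, −78 to −10 °C; 1 M HCl
Reagents that add atoms: iodomethane, CI
Why: Second Fráter–Seebach alkylation: in the chelated, fully substituted enolate, allylic strain holds the C3–H in the enolate plane and the C3 side chain over one face, so MeI enters from the other face and the methyl group ends anti and the allyl group syn to the C3 oxygen (zigzag projection), which is the (2S,3R) relation of C1 and C2.

Step 5
Reactants: 10 methyl (2S,3R)-3-hydroxy-2,6-dimethyl-2-(prop-2-en-1-yl)hept-6-enoate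
Product: 11 methyl (2S,3R)-3-[(tert-butyldimethylsilyl)oxy]-2,6-dimethyl-2-(prop-2-en-1-yl)hept-6-enoate
Conditions: TBSOTf, 2,6-lutidine, CH2Cl2, 0 °C to rt
Reagents that add atoms: tert-butyldimethylsilyl triflate, CC(C)(C)[Si](C)(C)OS(=O)(=O)C(F)(F)F
Why: Silylation with a silyl triflate and a hindered pyridine base is the standard protection of a secondary alcohol next to a quaternary carbon, and it blocks retro-aldol cleavage and competing acyl transfer later without touching a stereocentre.

Step 6
Reactants: 11 methyl (2S,3R)-3-[(tert-butyldimethylsilyl)oxy]-2,6-dimethyl-2-(prop-2-en-1-yl)hept-6-enoate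
Product: 13 methyl (2S,3R)-3-[(tert-butyldimethylsilyl)oxy]-2-methyl-6-oxo-2-(2-oxoethyl)heptanoate, via bis-ozonide 12 (not isolated)
Conditions: O3, CH2Cl2, −78 °C; PPh3, −78 °C to rt
Reagents that add atoms: ozone, [O-][O+]=O
Why: Ozonolysis with reductive work-up: both alkenes pass through the Criegee sequence to ozonides that PPh3 reduces, so allyl becomes the CH2CHO group (C8) and methallyl becomes the C5 methyl ketone, while ester, silyl ether and both stereocentres are inert.

Step 7
Reactants: 13 methyl (2S,3R)-3-[(tert-butyldimethylsilyl)oxy]-2-methyl-6-oxo-2-(2-oxoethyl)heptanoate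
Product: 16 (1S,2R,5S,8R)-2-[(tert-butyldimethylsilyl)oxy]-1,5-dimethyl-7-oxo-6-oxabicyclo[3.2.1]octane-8-carbaldehyde (formyl group over the O6–C7 bridge, silyloxy group equatorial), via pyrrolidine enamine 14 (not isolated), via tertiary aldol 15 (not isolated)
Conditions: pyrrolidine (20 mol %), AcOH (20 mol %), CH2Cl2 (0.05 M), rt
Reagents that add atoms: none
Why: Pyrrolidine condenses with the unhindered CH2CHO group much faster than with the methyl ketone, the (E)-enamine 14 adds through C8 to the C5 carbonyl, hydrolysis of the iminium ion returns the catalyst and gives aldol 15, and the C5 oxygen then displaces methoxide from the C7 ester. The closest known reactions are the secondary-amine-catalysed enolexo aldolization of keto aldehydes, amine-catalysed aldol–lactonization cascades and the first two stages (aldol addition, paraconic lactone formation) of the Stobbe condensation of succinic esters with ketones. The carbocycle C1–C2–C3–C4–C5–C8 closes in the 6-(enolexo)-exo-trig mode and the γ-lactone C1–C7–O6–C5–C8 in the 5-exo-trig mode by acyl substitution. C5 is controlled by the C1 stereocentre through the sink: aldol addition is reversible, and only the adduct whose C5 oxygen is cis (1,3-diaxial) to the ester on C1 can lactonize, which is also the chair that keeps both methyl groups and the C2 silyl ether equatorial. C8 is controlled by the same chair, in which the enamine arm is equatorial, so the formyl group ends over the hydrogen-free O6–C7 bridge and away from the axial hydrogens at C2 and C4; as this is also the more stable epimer, retro-aldol before lactonization or enolization afterwards can only correct it. The step needs the aldehyde as donor and the ketone as acceptor, which amine catalysis and the quaternary C1 secure (C8 is the only α-position of the aldehyde and the ester cannot enolize), and it needs acyl transfer to outrun loss of water and β-elimination of the carboxylate, which the geminal methyl groups at C1 and C5 (they hold oxygen and ester diaxial) and the buffered, base-free medium at room temperature favour.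

Step 8
Reactants: 16 (1S,2R,5S,8R)-2-[(tert-butyldimethylsilyl)oxy]-1,5-dimethyl-7-oxo-6-oxabicyclo[3.2.1]octane-8-carbaldehyde
Product: 17 (1S,2R,5S,8R)-2-[(tert-butyldimethylsilyl)oxy]-8-ethenyl-1,5-dimethyl-6-oxabicyclo[3.2.1]octan-7-one
Conditions: Zn, CH2Br2, TiCl4, THF, 5 °C (aged reagent); then 16, CH2Cl2, 0 °C to rt
Reagents that add atoms: dibromomethane, BrCBr
Why: Takai–Lombardo methylenation: the non-basic gem-dimetallic reagent adds to the aldehyde and loses metal oxide, does not attack lactones or silyl ethers and does not enolize, so C8 and the β-acyloxy bond C5–O6 should stay untouched and the acidifying group at C8 is removed for good.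

Step 9
Reactants: 17 (1S,2R,5S,8R)-2-[(tert-butyldimethylsilyl)oxy]-8-ethenyl-1,5-dimethyl-6-oxabicyclo[3.2.1]octan-7-one
Product: 18 (1S,2R,5S,8R)-2-[(tert-butyldimethylsilyl)oxy]-8-ethenyl-1,5-dimethyl-6-oxabicyclo[3.2.1]octan-7-ol (C7 epimers)
Conditions: i-Bu2AlH (1.2 equiv), CH2Cl2, −78 °C; aq. potassium sodium tartrate
Reagents that add atoms: none
Why: Partial reduction of a lactone with i-Bu2AlH: the aluminium hemiacetal of the neopentyl C7 carbonyl is stable at −78 °C, which prevents over-reduction, and the new C7 centre disappears in step 10.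

Step 10
Reactants: 18 (1S,2R,5S,8R)-2-[(tert-butyldimethylsilyl)oxy]-8-ethenyl-1,5-dimethyl-6-oxabicyclo[3.2.1]octan-7-ol
Product: 19 tert-butyl{[(1R,2R,5S,8R)-8-ethenyl-1,5-dimethyl-6-oxabicyclo[3.2.1]octan-2-yl]oxy}dimethylsilane
Conditions: Et3SiH, BF3·OEt2, CH2Cl2, −78 to −40 °C
Reagents that add atoms: none
Why: Ionic reduction of a lactol: BF3 ionizes the C7 hydroxyl to the O6=C7 oxocarbenium ion (double bond inside the two-atom bridge, not at a bridgehead), which Et3SiH captures, and at this stage the molecule holds no ketal or allylic alcohol, only a hindered silyl ether and a monosubstituted alkene that tolerate these conditions.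

Step 11
Reactants: 20 ethyl acetoacetate
Product: 21 ethyl (2E)-3-{[(trifluoromethyl)sulfonyl]oxy}but-2-enoate
Conditions: Tf2O, aq. Me4NOH, hexanes, 5 °C to rt
Reagents that add atoms: triflic anhydride, O=S(=O)(OS(=O)(=O)C(F)(F)F)C(F)(F)F
Why: O-Triflation of the acetoacetate enolate under Schotten–Baumann-type two-phase conditions: with the non-chelating tetramethylammonium counter-ion the enolate reacts in its extended form and gives the E-enol triflate, whereas a chelating lithium ion would give the Z isomer.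

Step 12
Reactants: 19 tert-butyl{[(1R,2R,5S,8R)-8-ethenyl-1,5-dimethyl-6-oxabicyclo[3.2.1]octan-2-yl]oxy}dimethylsilane; 21 ethyl (2E)-3-{[(trifluoromethyl)sulfonyl]oxy}but-2-enoate
Product: 23 ethyl (2E)-5-{(1R,2R,5S,8R)-2-[(tert-butyldimethylsilyl)oxy]-1,5-dimethyl-6-oxabicyclo[3.2.1]octan-8-yl}-3-methylpent-2-enoate, via B-alkyl borane 22 (not isolated)
Conditions: 9-BBN, THF, rt; then 21, PdCl2(dppf) (5 mol %), aq. K3PO4, DMF, rt to 50 °C
Reagents that add atoms: none
Why: Anti-Markovnikov hydroboration of the monosubstituted alkene followed by B-alkyl Suzuki–Miyaura coupling, which proceeds with retention of the enol triflate geometry and so fixes the E-trisubstituted alkene without an isomer-forming olefination.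

Step 13
Reactants: 23 ethyl (2E)-5-{(1R,2R,5S,8R)-2-[(tert-butyldimethylsilyl)oxy]-1,5-dimethyl-6-oxabicyclo[3.2.1]octan-8-yl}-3-methylpent-2-enoate
Product: 24 (2E)-5-{(1R,2R,5S,8R)-2-[(tert-butyldimethylsilyl)oxy]-1,5-dimethyl-6-oxabicyclo[3.2.1]octan-8-yl}-3-methylpent-2-en-1-ol
Conditions: i-Bu2AlH (2.5 equiv), CH2Cl2, −78 °C; aq. potassium sodium tartrate
Reagents that add atoms: none
Why: 1,2-Reduction of an α,β-unsaturated ester with i-Bu2AlH gives the allylic alcohol with the alkene geometry retained, and the silyl ether and cyclic ether are inert.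

Step 14
Reactants: 24 (2E)-5-{(1R,2R,5S,8R)-2-[(tert-butyldimethylsilyl)oxy]-1,5-dimethyl-6-oxabicyclo[3.2.1]octan-8-yl}-3-methylpent-2-en-1-ol; 25 umbelliferone
Product: 26 7-{[(2E)-5-{(1R,2R,5S,8R)-2-[(tert-butyldimethylsilyl)oxy]-1,5-dimethyl-6-oxabicyclo[3.2.1]octan-8-yl}-3-methylpent-2-en-1-yl]oxy}-2H-chromen-2-one
Conditions: PPh3, DIAD, THF, 0 °C to rt
Reagents that add atoms: none
Why: Mitsunobu etherification: the acidic phenol protonates the betaine and displaces the primary allylic oxyphosphonium group directly (SN2), so neither allylic transposition nor E/Z scrambling is expected, and the only other hydroxyl group is still silylated.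

Step 15
Reactants: 26 7-{[(2E)-5-{(1R,2R,5S,8R)-2-[(tert-butyldimethylsilyl)oxy]-1,5-dimethyl-6-oxabicyclo[3.2.1]octan-8-yl}-3-methylpent-2-en-1-yl]oxy}-2H-chromen-2-one
Product: 27 7-{[(2E)-5-[(1R,2R,5S,8R)-2-hydroxy-1,5-dimethyl-6-oxabicyclo[3.2.1]octan-8-yl]-3-methylpent-2-en-1-yl]oxy}-2H-chromen-2-one (CNP0178104.1)
Conditions: n-Bu4NF, AcOH, THF, rt to 40 °C
Reagents that add atoms: none
Why: Fluoride desilylation driven by the Si–F bond, buffered with acetic acid so that the coumarin lactone and the allyl aryl ether are not exposed to base, with retention at C2 because only the O–Si bond breaks.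

Compound list
1 | methyl acetoacetate | CC(=O)CC(=O)OC | starting material
2 | methallyl chloride (3-chloro-2-methylprop-1-ene) | C=C(C)CCl | starting material
3 | sodium lithium dianion (bis-enolate) of 1 | C=C([O-])C=C([O-])OC.[Na+].[Li+] | intermediate
4 | methyl 6-methyl-3-oxohept-6-enoate | C=C(C)CCC(=O)CC(=O)OC | intermediate
5 | methyl (3R)-3-hydroxy-6-methylhept-6-enoate | C=C(C)CC[C@@H](O)CC(=O)OC | intermediate
6 | allyl bromide | C=CCBr | starting material
7 | dilithium alkoxide enolate of 5 (enolate oxygen cis to C3) | C=C(C)CC[C@@H]([O-])/C=C(\[O-])OC.[Li+].[Li+] | intermediate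
8 | methyl (2R,3R)-3-hydroxy-6-methyl-2-(prop-2-en-1-yl)hept-6-enoate | C=C(C)CC[C@@H](O)[C@@H](CC=C)C(=O)OC | intermediate
9 | dilithium alkoxide enolate of 8 (enolate oxygen cis to C3) | C=C(C)CC[C@@H]([O-])/C(CC=C)=C(\[O-])OC.[Li+].[Li+] | intermediate
10 | methyl (2S,3R)-3-hydroxy-2,6-dimethyl-2-(prop-2-en-1-yl)hept-6-enoate | C=C(C)CC[C@@H](O)[C@](C)(CC=C)C(=O)OC | intermediate
11 | methyl (2S,3R)-3-[(tert-butyldimethylsilyl)oxy]-2,6-dimethyl-2-(prop-2-en-1-yl)hept-6-enoate | C=C(C)CC[C@@H](O[Si](C)(C)C(C)(C)C)[C@](C)(CC=C)C(=O)OC | intermediate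
12 | methyl (2S,3R)-3-[(tert-butyldimethylsilyl)oxy]-2-methyl-5-(3-methyl-1,2,4-trioxolan-3-yl)-2-[(1,2,4-trioxolan-3-yl)methyl]pentanoate (ozonide carbons unassigned) | CC1(OCOO1)CC[C@@H](O[Si](C)(C)C(C)(C)C)[C@](C)(CC2OCOO2)C(=O)OC | intermediate
13 | methyl (2S,3R)-3-[(tert-butyldimethylsilyl)oxy]-2-methyl-6-oxo-2-(2-oxoethyl)heptanoate | O=CC[C@](C)(C(=O)OC)[C@H](O[Si](C)(C)C(C)(C)C)CCC(C)=O | intermediate
14 | methyl (2S,3R)-3-[(tert-butyldimethylsilyl)oxy]-2-methyl-6-oxo-2-[(E)-2-(pyrrolidin-1-yl)ethenyl]heptanoate | CC(=O)CC[C@@H](O[Si](C)(C)C(C)(C)C)[C@](C)(/C=C/N1CCCC1)C(=O)OC | intermediate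
15 | methyl (1S,2R,3S,6R)-6-[(tert-butyldimethylsilyl)oxy]-2-formyl-3-hydroxy-1,3-dimethylcyclohexane-1-carboxylate | O=C[C@@H]1[C@](C)(C(=O)OC)[C@H](O[Si](C)(C)C(C)(C)C)CC[C@]1(C)O | intermediate
16 | (1S,2R,5S,8R)-2-[(tert-butyldimethylsilyl)oxy]-1,5-dimethyl-7-oxo-6-oxabicyclo[3.2.1]octane-8-carbaldehyde | O=C[C@@H]1[C@]2(C)C(=O)O[C@@]1(C)CC[C@H]2O[Si](C)(C)C(C)(C)C | intermediate
17 | (1S,2R,5S,8R)-2-[(tert-butyldimethylsilyl)oxy]-8-ethenyl-1,5-dimethyl-6-oxabicyclo[3.2.1]octan-7-one | C=C[C@@H]1[C@]2(C)C(=O)O[C@@]1(C)CC[C@H]2O[Si](C)(C)C(C)(C)C | intermediate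
18 | (1S,2R,5S,8R)-2-[(tert-butyldimethylsilyl)oxy]-8-ethenyl-1,5-dimethyl-6-oxabicyclo[3.2.1]octan-7-ol (C7 epimers) | C=C[C@@H]1[C@]2(C)C(O)O[C@@]1(C)CC[C@H]2O[Si](C)(C)C(C)(C)C | intermediate
19 | tert-butyl{[(1R,2R,5S,8R)-8-ethenyl-1,5-dimethyl-6-oxabicyclo[3.2.1]octan-2-yl]oxy}dimethylsilane | C=C[C@@H]1[C@]2(C)CO[C@@]1(C)CC[C@H]2O[Si](C)(C)C(C)(C)C | intermediate
20 | ethyl acetoacetate | CCOC(=O)CC(C)=O | starting material
21 | ethyl (2E)-3-{[(trifluoromethyl)sulfonyl]oxy}but-2-enoate | CCOC(=O)/C=C(\C)OS(=O)(=O)C(F)(F)F | intermediate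
22 | 9-{2-[(1R,2R,5S,8R)-2-[(tert-butyldimethylsilyl)oxy]-1,5-dimethyl-6-oxabicyclo[3.2.1]octan-8-yl]ethyl}-9-borabicyclo[3.3.1]nonane | C1CC2CCCC(C1)B2CC[C@@H]3[C@]4(C)CO[C@@]3(C)CC[C@H]4O[Si](C)(C)C(C)(C)C | intermediate
23 | ethyl (2E)-5-{(1R,2R,5S,8R)-2-[(tert-butyldimethylsilyl)oxy]-1,5-dimethyl-6-oxabicyclo[3.2.1]octan-8-yl}-3-methylpent-2-enoate | CCOC(=O)/C=C(\C)CC[C@@H]1[C@]2(C)CO[C@@]1(C)CC[C@H]2O[Si](C)(C)C(C)(C)C | intermediate
24 | (2E)-5-{(1R,2R,5S,8R)-2-[(tert-butyldimethylsilyl)oxy]-1,5-dimethyl-6-oxabicyclo[3.2.1]octan-8-yl}-3-methylpent-2-en-1-ol | OC/C=C(\C)CC[C@@H]1[C@]2(C)CO[C@@]1(C)CC[C@H]2O[Si](C)(C)C(C)(C)C | intermediate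
25 | umbelliferone (7-hydroxy-2H-chromen-2-one) | Oc1ccc2ccc(=O)oc2c1 | starting material
26 | 7-{[(2E)-5-{(1R,2R,5S,8R)-2-[(tert-butyldimethylsilyl)oxy]-1,5-dimethyl-6-oxabicyclo[3.2.1]octan-8-yl}-3-methylpent-2-en-1-yl]oxy}-2H-chromen-2-one | C/C(=C\COc1ccc2ccc(=O)oc2c1)CC[C@@H]1[C@]2(C)CO[C@@]1(C)CC[C@H]2O[Si](C)(C)C(C)(C)C | intermediate
27 | 7-{[(2E)-5-[(1R,2R,5S,8R)-2-hydroxy-1,5-dimethyl-6-oxabicyclo[3.2.1]octan-8-yl]-3-methylpent-2-en-1-yl]oxy}-2H-chromen-2-one | C/C(=C\COc1ccc2ccc(=O)oc2c1)CC[C@@H]1[C@]2(C)CO[C@@]1(C)CC[C@H]2O | target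

Total step count: 15.
Longest linear sequence: 14 steps (steps 1–10 and 12–15, from 1). Step 11 is a one-step side branch.

Steps most likely to fail

Step 7. Four processes threaten it.
- The tertiary aldol may lose water before acyl transfer.
- The lactone may be reopened by β-elimination of the carboxylate from the enol or enamine of the product. This is the last stage of a Stobbe sequence.
- The pairing may cross over, so that the ketone α-carbon C4 attacks the aldehyde.
- C–C bond formation between two fully substituted neighbours may be too slow.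

The fallback sets out from 11 and comes back at 17, so it also passes by steps 6 and 8. It replaces the enamine donor with an allylmetal donor. Sulfoxide-promoted allylic C–H acetoxylation of the monosubstituted alkene of 11 (Pd(OAc)2, 1,4-benzoquinone, DMSO/AcOH, 40 °C) should give methyl (2S,3R)-2-[(1E)-3-acetoxyprop-1-en-1-yl]-3-[(tert-butyldimethylsilyl)oxy]-2,6-dimethylhept-6-enoate F1. Lemieux–Johnson cleavage of the more electron-rich and unhindered 1,1-disubstituted alkene (OsO4 cat., NaIO4, 2,6-lutidine, dioxane/H2O) should give methyl (2S,3R)-2-[(1E)-3-acetoxyprop-1-en-1-yl]-3-[(tert-butyldimethylsilyl)oxy]-2-methyl-6-oxoheptanoate F2. Pd(PPh3)4 and InI in THF convert the allylic acetate, through reductive transmetalation of the π-allylpalladium complex, into an allylindium reagent. This reagent adds through its γ-carbon C8 to the C5 ketone and gives methyl (1S,2R,3S,6R)-6-[(tert-butyldimethylsilyl)oxy]-2-ethenyl-3-hydroxy-1,3-dimethylcyclohexane-1-carboxylate F3. A catalytic amount of NaH in THF then closes the lactone to 17. No C8–H next to a carbonyl group is ever present, so β-elimination is excluded. The addition is irreversible, so an adduct with the C5 oxygen trans to the ester would stay unlactonized and would have to be separated.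

Step 8. Addition to a formyl group flanked by two quaternary carbons may be sluggish. During a long exposure to the Lewis-acidic reagent, enolization with β-elimination of the carboxylate may then take over.

The fallback sets out from 16 and comes back at 23. It uses a weakly basic, stabilized phosphonate carbanion, the standard olefination for β-acyloxy aldehydes, and builds the alkene by a second olefination instead of by cross-coupling. Masamune–Roush Horner–Wadsworth–Emmons reaction (dimethyl (2-oxopropyl)phosphonate, LiCl, i-Pr2NEt, MeCN, rt) should give (1S,2R,5S,8R)-2-[(tert-butyldimethylsilyl)oxy]-1,5-dimethyl-8-[(1E)-3-oxobut-1-en-1-yl]-6-oxabicyclo[3.2.1]octan-7-one F4. Hydrogenation (H2, Pd on carbon, EtOAc) gives (1S,2R,5S,8R)-2-[(tert-butyldimethylsilyl)oxy]-1,5-dimethyl-8-(3-oxobutyl)-6-oxabicyclo[3.2.1]octan-7-one F5. i-Bu2AlH (3 equiv, CH2Cl2, −78 °C) reduces ketone and lactone together to (1S,2R,5S,8R)-2-[(tert-butyldimethylsilyl)oxy]-8-(3-hydroxybutyl)-1,5-dimethyl-6-oxabicyclo[3.2.1]octan-7-ol F6. Et3SiH/BF3·OEt2 at −78 °C removes only the lactol hydroxyl and gives 4-{(1R,2R,5S,8R)-2-[(tert-butyldimethylsilyl)oxy]-1,5-dimethyl-6-oxabicyclo[3.2.1]octan-8-yl}butan-2-ol F7. Dess–Martin oxidation gives 4-{(1R,2R,5S,8R)-2-[(tert-butyldimethylsilyl)oxy]-1,5-dimethyl-6-oxabicyclo[3.2.1]octan-8-yl}butan-2-one F8. Triethyl phosphonoacetate with NaH in THF then leads to 23, and the minor Z isomer is removed by chromatography.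

Step 10. BF3 may cleave the silyl ether. The tertiary C5–O6 bond may ionize. Reduction may also run through the open hydroxy aldehyde form instead of the oxocarbenium ion.

The fallback sets out from 17 and comes back at 19. It closes the ether by substitution instead of by ionic reduction. LiAlH4 in THF at 0 °C should open the lactone to (1S,2R,3R,4R)-4-[(tert-butyldimethylsilyl)oxy]-2-ethenyl-3-(hydroxymethyl)-1,3-dimethylcyclohexan-1-ol F9. MsCl and Et3N in CH2Cl2 at −20 °C sulfonylate only the primary alcohol and give {(1R,2R,3S,6R)-6-[(tert-butyldimethylsilyl)oxy]-2-ethenyl-3-hydroxy-1,3-dimethylcyclohexyl}methyl methanesulfonate F10. KOt-Bu in THF (0 °C to reflux) then effects the 5-exo-tet Williamson closure by the 1,3-diaxial tertiary alkoxide to give 19.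

Further compounds
F1 | step 7 | methyl (2S,3R)-2-[(1E)-3-acetoxyprop-1-en-1-yl]-3-[(tert-butyldimethylsilyl)oxy]-2,6-dimethylhept-6-enoate | C=C(C)CC[C@@H](O[Si](C)(C)C(C)(C)C)[C@](C)(/C=C/COC(C)=O)C(=O)OC
F2 | step 7 | methyl (2S,3R)-2-[(1E)-3-acetoxyprop-1-en-1-yl]-3-[(tert-butyldimethylsilyl)oxy]-2-methyl-6-oxoheptanoate | CC(=O)CC[C@@H](O[Si](C)(C)C(C)(C)C)[C@](C)(/C=C/COC(C)=O)C(=O)OC
F3 | step 7 | methyl (1S,2R,3S,6R)-6-[(tert-butyldimethylsilyl)oxy]-2-ethenyl-3-hydroxy-1,3-dimethylcyclohexane-1-carboxylate | C=C[C@@H]1[C@](C)(C(=O)OC)[C@H](O[Si](C)(C)C(C)(C)C)CC[C@]1(C)O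
F4 | step 8 | (1S,2R,5S,8R)-2-[(tert-butyldimethylsilyl)oxy]-1,5-dimethyl-8-[(1E)-3-oxobut-1-en-1-yl]-6-oxabicyclo[3.2.1]octan-7-one | CC(=O)/C=C/[C@@H]1[C@]2(C)C(=O)O[C@@]1(C)CC[C@H]2O[Si](C)(C)C(C)(C)C
F5 | step 8 | (1S,2R,5S,8R)-2-[(tert-butyldimethylsilyl)oxy]-1,5-dimethyl-8-(3-oxobutyl)-6-oxabicyclo[3.2.1]octan-7-one | CC(=O)CC[C@@H]1[C@]2(C)C(=O)O[C@@]1(C)CC[C@H]2O[Si](C)(C)C(C)(C)C
F6 | step 8 | (1S,2R,5S,8R)-2-[(tert-butyldimethylsilyl)oxy]-8-(3-hydroxybutyl)-1,5-dimethyl-6-oxabicyclo[3.2.1]octan-7-ol (epimers at C7 and at the side-chain carbinol) | CC(O)CC[C@@H]1[C@]2(C)C(O)O[C@@]1(C)CC[C@H]2O[Si](C)(C)C(C)(C)C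
F7 | step 8 | 4-{(1R,2R,5S,8R)-2-[(tert-butyldimethylsilyl)oxy]-1,5-dimethyl-6-oxabicyclo[3.2.1]octan-8-yl}butan-2-ol (carbinol epimers) | CC(O)CC[C@@H]1[C@]2(C)CO[C@@]1(C)CC[C@H]2O[Si](C)(C)C(C)(C)C
F8 | step 8 | 4-{(1R,2R,5S,8R)-2-[(tert-butyldimethylsilyl)oxy]-1,5-dimethyl-6-oxabicyclo[3.2.1]octan-8-yl}butan-2-one | CC(=O)CC[C@@H]1[C@]2(C)CO[C@@]1(C)CC[C@H]2O[Si](C)(C)C(C)(C)C
F9 | step 10 | (1S,2R,3R,4R)-4-[(tert-butyldimethylsilyl)oxy]-2-ethenyl-3-(hydroxymethyl)-1,3-dimethylcyclohexan-1-ol | C=C[C@@H]1[C@](C)(CO)[C@H](O[Si](C)(C)C(C)(C)C)CC[C@]1(C)O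
F10 | step 10 | {(1R,2R,3S,6R)-6-[(tert-butyldimethylsilyl)oxy]-2-ethenyl-3-hydroxy-1,3-dimethylcyclohexyl}methyl methanesulfonate | C=C[C@@H]1[C@](C)(COS(C)(=O)=O)[C@H](O[Si](C)(C)C(C)(C)C)CC[C@]1(C)O
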